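## Retrosynthetic overview

1. The target, (2S,5S,6R)-1,16-didehydro-2,6-cyclolycopen-5-ol, is cut at C11=C12 (Wittig) into a ring-end C15 phosphonium salt and a C25 polyenal; the polyenal is cut at C11'=C12' into the ψ-C15 phosphonium salt (from pseudoionone) and the C10 dialdehyde.
2. The only ring, cyclopentane C2–C3–C4–C5–C6, is closed at C2–C6 by a biomimetic epoxide-opening cation–olefin cyclization of an acyclic (5Z)-5,6-epoxy-ψ end group truncated at C11. In one operation it closes the ring, sets C6 and C2, and creates the isopropenyl group by loss of a C16 proton.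
3. Enabling feature: the tertiary carbinol C5 lies next to the ring methine C6, which is allylic to C7=C8; this is the imprint of a 5,6-epoxide opened at its allylic carbon. C2, reached through C3–C4, carries C1 at the oxidation level of a quenched tertiary cation (isopropenyl C1(=C16)C17).
4. The cis-epoxide comes from nerol by Sharpless epoxidation, which fixes C5. Inversion at C6 then puts the chain cis to O5; O5 ends trans to C1 and cannot bridge to the cation, so proton loss is the exit. C7–C11 is attached before ring closure so that C6 is dienyl-activated, but not so stabilised that closure becomes reversible.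
5. Ring order: the cyclopentane (step 6) is the only ring; the polyene is assembled afterwards.

Key step: step 6

Remark on numbering: carotenoid numbering is used for the target and its fragments (C1–C20 for the ring half, primed numbers for the ψ half).
Assumption: pseudoionone 14 is taken as its (3E,5E) isomer; any (5Z) material of technical grades is removed when salt 16 is crystallised.

## Route

Step 1
Reactants: 1 nerol
Product: 2 (2R,3S)-2,3-epoxynerol
Conditions: Ti(OiPr)4 (cat.), D-(−)-diethyl tartrate (cat.), t-BuOOH, 4 Å molecular sieves, CH2Cl2, −20 °C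
Reagents that add atoms: tert-butyl hydroperoxide, CC(C)(C)OO
Why: Sharpless asymmetric epoxidation: the titanium tartrate complex binds the allylic alcohol and delivers oxygen only to its alkene, D-(−)-tartrate giving the (2R,3S) cis-epoxide, which fixes C5 (S) of the target and the C6 centre that is inverted later, while the remote trisubstituted alkene does not react.

Step 2
Reactants: 2 (2R,3S)-2,3-epoxynerol
Product: 3 (2S,3S)-2,3-epoxyneral
Conditions: TEMPO (cat.), PhI(OAc)2, CH2Cl2, rt
Reagents that add atoms: none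
Why: Oxoammonium (TEMPO/PhI(OAc)2) oxidation of the primary alcohol under neutral conditions stops at the aldehyde and leaves the epoxide and its α-stereocentre untouched.

Step 3
Reactants: 3 (2S,3S)-2,3-epoxyneral; 4 triethyl (2E)-3-methyl-4-phosphonobut-2-enoate
Product: 6 ethyl (2E,4E)-3-methyl-5-[(2R,3S)-3-methyl-3-(4-methylpent-3-en-1-yl)oxiran-2-yl]penta-2,4-dienoate, via lithiated phosphonate 5 (not isolated)
Conditions: LiN(SiMe3)2, THF, −78 °C; then 3, −78 to 0 °C
Reagents that add atoms: none
Why: Horner–Wadsworth–Emmons olefination: the vinylogous phosphonate anion reacts through the carbon next to phosphorus and should give the new C7=C8 bond E and the C9=C10 bond mainly E (minor Z isomer removed by chromatography), the non-enolisable epoxy aldehyde tolerating the amide base at low temperature.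

Step 4
Reactants: 6 epoxy dienoate
Product: 7 (2E,4E)-3-methyl-5-[(2R,3S)-3-methyl-3-(4-methylpent-3-en-1-yl)oxiran-2-yl]penta-2,4-dien-1-ol
Conditions: i-Bu2AlH, CH2Cl2, −78 °C; aq. Rochelle salt
Reagents that add atoms: none
Why: 1,2-Reduction of the conjugated ester by i-Bu2AlH at −78 °C should give the allylic alcohol faster than the aluminium hydride can open the epoxide.

Step 5
Reactants: 7 epoxy dienol
Product: 8 tert-butyldiphenylsilyl ether of 7
Conditions: t-BuPh2SiCl, imidazole, CH2Cl2, 0 °C to rt
Reagents that add atoms: tert-butyl(chloro)diphenylsilane, CC(C)(C)[Si](Cl)(c1ccccc1)c1ccccc1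
Why: Standard silylation of the primary alcohol; the tert-butyldiphenylsilyl ether is chosen because it neither participates as a neighbouring group nor ionises under the silyl triflate of the next step.

Step 6
Reactants: 8 tert-butyldiphenylsilyl ether of the epoxy dienol
Product: 11 tert-butyldiphenylsilyl ether of (2E,4E)-3-methyl-5-[(1R,2S,5S)-2-methyl-5-(prop-1-en-2-yl)-2-(trimethylsilyloxy)cyclopentyl]penta-2,4-dien-1-ol, via O-silyl oxiranium triflate 9 (not isolated), via tertiary carbocation triflate 10 (not isolated)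
Conditions: Me3SiOTf (1.1 equiv), 2,6-di-tert-butyl-4-methylpyridine (1.5 equiv), CH2Cl2, −78 °C; Et3N, then aq. NaHCO3
Reagents that add atoms: trimethylsilyl trifluoromethanesulfonate, C[Si](C)(C)OS(=O)(=O)C(F)(F)F
Why: Me3SiOTf silylates the epoxide oxygen (9); the C6–O bond, allylic to the C7=C8–C9=C10 diene, is the one that lengthens, and the C1=C2 alkene attacks C6 anti to the departing oxygen to give tertiary C1 cation 10, from which the hindered pyridine removes a methyl proton to form the isopropenyl group, O5 ending as its trimethylsilyl ether. The closest known reaction type is the Lewis-acid-promoted epoxide-initiated cation–olefin cyclization, and on this same bond the acid-induced 2,6-cyclization of the 5,6-epoxide of a lycopene end group. The cyclopentane C2–C3–C4–C5–C6 closes in a 5-exo-trig mode at the alkene (C1 stays outside the ring) and in an endo mode at the epoxide (the distal carbon C6 is attacked), the mode that an alkenyl group on the distal carbon is known to enforce. C5 is carried over from the Sharpless epoxide with its C–O bond intact; C6 is set by inversion, which from the cis-epoxide places the dienyl chain cis to O5 and trans to the C5 methyl; C2 is set by an envelope-like transition state in which the incipient CMe2 cation lies anti to the C7 substituent (2,6-trans). The step needs C6–O over C5–O cleavage (dienyl stabilisation at C6, and no ring of workable size can form from C5), ring closure faster than 1,2-shift or proton loss from the dienyl cation (five-membered closure by a trisubstituted alkene at −78 °C, a silyl ether and not an ester at C11), and methyl over C2–H deprotonation (bulky base, six methyl protons against one hindered methine). Because O5 ends trans to C1 it cannot bridge to the cation, so the oxabicyclic ether open to the trans-epoxide series is excluded.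

Step 7
Reactants: 11 bis-silyl ether
Product: 12 (1S,2R,3S)-2-[(1E,3E)-5-hydroxy-3-methylpenta-1,3-dien-1-yl]-1-methyl-3-(prop-1-en-2-yl)cyclopentan-1-ol
Conditions: n-Bu4NF (2.5 equiv), THF, 0 °C to rt
Reagents that add atoms: none
Why: Fluoride-induced desilylation removes both silyl ethers (strong Si–F bond) without touching the alkenes or the stereocentres.

Step 8
Reactants: 12 diol
Product: 13 {(2E,4E)-5-[(1R,2S,5S)-2-hydroxy-2-methyl-5-(prop-1-en-2-yl)cyclopentyl]-3-methylpenta-2,4-dien-1-yl}triphenylphosphonium bromide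
Conditions: PPh3·HBr, MeOH, 0 °C to rt; precipitation from EtOAc
Reagents that add atoms: triphenylphosphine hydrobromide, [Br-].c1ccccc1[PH+](c1ccccc1)c1ccccc1
Why: Phosphonium salt formation from an allylic alcohol with PPh3·HBr (acid-assisted substitution by triphenylphosphine at the primary dienylic carbon), conditions under which the saturated tertiary alcohol and the isolated isopropenyl group should be inert, as hydroxylated end groups are in carotenoid C15 salts.

Step 9
Reactants: 14 (3E,5E)-pseudoionone
Product: 15 vinyl-ψ-ionol [(4E,6E)-3,7,11-trimethyldodeca-1,4,6,10-tetraen-3-ol; racemic]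
Conditions: CH2=CHMgBr, THF, 0 °C; aq. NH4Cl
Reagents that add atoms: vinylmagnesium bromide, C=C[Mg]Br
Why: Grignard 1,2-addition of the hard vinylmagnesium reagent to the ketone carbonyl of the dienone; the racemic carbinol centre is destroyed in the next step.

Step 10
Reactants: 15 vinyl-ψ-ionol
Product: 16 [(2E,4E,6E)-3,7,11-trimethyldodeca-2,4,6,10-tetraen-1-yl]triphenylphosphonium bromide
Conditions: PPh3·HBr, MeOH, rt; crystallisation
Reagents that add atoms: triphenylphosphine hydrobromide, [Br-].c1ccccc1[PH+](c1ccccc1)c1ccccc1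
Why: PPh3·HBr converts the tertiary vinyl carbinol into the primary phosphonium salt with allylic transposition (ionisation to the delocalised cation, phosphine attack at the unhindered terminus), the all-E salt being purified by crystallisation.

Step 11
Reactants: 16 ψ-C15 phosphonium bromide; 17 (2E,4E,6E)-2,7-dimethylocta-2,4,6-trienedial (3 equiv)
Product: 19 (2E,4E,6E,8E,10E,12E,14E)-2,7,11,15,19-pentamethylicosa-2,4,6,8,10,12,14,18-octaenal (apo-12'-lycopenal), via ylide 18 (not isolated)
Conditions: NaOMe, MeOH/CH2Cl2, 0 °C to rt; then heptane, reflux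
Reagents that add atoms: none
Why: Wittig olefination of one formyl group: the dialdehyde is used in excess and the monoadduct aldehyde, conjugated to a longer polyene, is less electrophilic, while heating should equilibrate the new disubstituted C11'=C12' bond to E.

Step 12
Reactants: 13 ring-end C15 phosphonium bromide; 19 apo-12'-lycopenal
Product: 21 (2S,5S,6R)-1,16-didehydro-2,6-cyclolycopen-5-ol (target), via ylide 20 (not isolated)
Conditions: NaOMe, MeOH/CH2Cl2, 0 °C to rt, dark, Ar; then heptane, 90 °C; crystallisation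
Reagents that add atoms: none
Why: Wittig olefination forming C11=C12, the standard carotenoid coupling, which tolerates a free tertiary hydroxyl; brief heating should convert the hindered 11Z isomer into the all-E compound, and no stereocentre is involved.

## Compound list

1 | nerol, (2Z)-3,7-dimethylocta-2,6-dien-1-ol | CC(C)=CCC/C(C)=C\CO | starting material
2 | (2R,3S)-2,3-epoxynerol, [(2R,3S)-3-methyl-3-(4-methylpent-3-en-1-yl)oxiran-2-yl]methanol (cis-epoxide) | OC[C@H]1O[C@@]1(C)CCC=C(C)C | intermediate
3 | (2S,3S)-2,3-epoxyneral, (2S,3S)-3-methyl-3-(4-methylpent-3-en-1-yl)oxirane-2-carbaldehyde | O=C[C@H]1O[C@@]1(C)CCC=C(C)C | intermediate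
4 | triethyl (2E)-3-methyl-4-phosphonobut-2-enoate | CCOC(=O)/C=C(\C)CP(=O)(OCC)OCC | starting material
5 | lithiated phosphonate (delocalised anion of 4, no fixed geometry) | [Li+].CCOC(=O)C=C(C)[CH-]P(=O)(OCC)OCC | intermediate (not isolated)
6 | ethyl (2E,4E)-3-methyl-5-[(2R,3S)-3-methyl-3-(4-methylpent-3-en-1-yl)oxiran-2-yl]penta-2,4-dienoate | CCOC(=O)/C=C(C)/C=C/[C@H]1O[C@@]1(C)CCC=C(C)C | intermediate
7 | (2E,4E)-3-methyl-5-[(2R,3S)-3-methyl-3-(4-methylpent-3-en-1-yl)oxiran-2-yl]penta-2,4-dien-1-ol | OC/C=C(C)/C=C/[C@H]1O[C@@]1(C)CCC=C(C)C | intermediate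
8 | tert-butyldiphenylsilyl ether of 7 | CC(C)(C)[Si](c1ccccc1)(c1ccccc1)OC/C=C(C)/C=C/[C@H]2O[C@@]2(C)CCC=C(C)C | intermediate
9 | O-trimethylsilyl oxiranium triflate of 8 | CC(C)(C)[Si](c1ccccc1)(c1ccccc1)OC/C=C(C)/C=C/[C@H]2[O+]([Si](C)(C)C)[C@@]2(C)CCC=C(C)C.[O-]S(=O)(=O)C(F)(F)F | intermediate (not isolated)
10 | tertiary C1 carbocation (triflate ion pair) of the closed cyclopentane | C[C+](C)[C@H]1CC[C@](C)(O[Si](C)(C)C)[C@@H]1/C=C/C(C)=C/CO[Si](c2ccccc2)(c3ccccc3)C(C)(C)C.[O-]S(=O)(=O)C(F)(F)F | intermediate (not isolated)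
11 | tert-butyldiphenylsilyl ether of (2E,4E)-3-methyl-5-[(1R,2S,5S)-2-methyl-5-(prop-1-en-2-yl)-2-(trimethylsilyloxy)cyclopentyl]penta-2,4-dien-1-ol | C=C(C)[C@H]1CC[C@](C)(O[Si](C)(C)C)[C@@H]1/C=C/C(C)=C/CO[Si](c2ccccc2)(c2ccccc2)C(C)(C)C | intermediate
12 | (1S,2R,3S)-2-[(1E,3E)-5-hydroxy-3-methylpenta-1,3-dien-1-yl]-1-methyl-3-(prop-1-en-2-yl)cyclopentan-1-ol | C=C(C)[C@H]1CC[C@](C)(O)[C@@H]1/C=C/C(C)=C/CO | intermediate
13 | {(2E,4E)-5-[(1R,2S,5S)-2-hydroxy-2-methyl-5-(prop-1-en-2-yl)cyclopentyl]-3-methylpenta-2,4-dien-1-yl}triphenylphosphonium bromide | C=C(C)[C@H]1CC[C@](C)(O)[C@@H]1/C=C/C(C)=C/C[P+](c2ccccc2)(c2ccccc2)c2ccccc2.[Br-] | intermediate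
14 | (3E,5E)-pseudoionone, (3E,5E)-6,10-dimethylundeca-3,5,9-trien-2-one | CC(=O)/C=C/C=C(\C)CCC=C(C)C | starting material
15 | vinyl-ψ-ionol, (4E,6E)-3,7,11-trimethyldodeca-1,4,6,10-tetraen-3-ol (racemic) | C=CC(C)(O)/C=C/C=C(\C)CCC=C(C)C | intermediate
16 | [(2E,4E,6E)-3,7,11-trimethyldodeca-2,4,6,10-tetraen-1-yl]triphenylphosphonium bromide | CC(C)=CCC/C(C)=C/C=C/C(C)=C/C[P+](c1ccccc1)(c1ccccc1)c1ccccc1.[Br-] | intermediate
17 | (2E,4E,6E)-2,7-dimethylocta-2,4,6-trienedial (C10 dialdehyde) | O=C/C(C)=C/C=C/C=C(C)/C=O | starting material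
18 | ylide of 16, [(2E,4E,6E)-3,7,11-trimethyldodeca-2,4,6,10-tetraen-1-ylidene]triphenylphosphorane | CC(C)=CCC/C(C)=C/C=C/C(C)=C/C=P(c1ccccc1)(c1ccccc1)c1ccccc1 | intermediate (not isolated)
19 | (2E,4E,6E,8E,10E,12E,14E)-2,7,11,15,19-pentamethylicosa-2,4,6,8,10,12,14,18-octaenal (apo-12'-lycopenal) | O=C/C(C)=C/C=C/C=C(C)/C=C/C=C(C)/C=C/C=C(\C)CCC=C(C)C | intermediate
20 | ylide of 13 | C=C(C)[C@H]1CC[C@](C)(O)[C@@H]1/C=C/C(C)=C/C=P(c2ccccc2)(c2ccccc2)c2ccccc2 | intermediate (not isolated)
21 | (2S,5S,6R)-1,16-didehydro-2,6-cyclolycopen-5-ol; (1S,2R,3S)-2-[(1E,3E,5E,7E,9E,11E,13E,15E,17E,19E)-3,7,12,16,20,24-hexamethylpentacosa-1,3,5,7,9,11,13,15,17,19,23-undecaen-1-yl]-1-methyl-3-(prop-1-en-2-yl)cyclopentan-1-ol | C=C(C)[C@H]1CC[C@](C)(O)[C@@H]1/C=C/C(C)=C/C=C/C(C)=C/C=C/C=C(C)/C=C/C=C(C)/C=C/C=C(\C)CCC=C(C)C | target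

## Step count and risks

Total step count: 12. Longest linear sequence: 9 (steps 1–8 and 12, from nerol).

**Step 6 (key step).** What may go wrong: the silylated epoxide may ionise toward tertiary C5 and collapse by a 1,2-shift; the dienyl cation may lose a proton before the unactivated alkene closes the ring; and the C1 cation may shed its proton unselectively, giving the isopropylidene isomer. Fallback (sets out from 2, comes back at 11): replace proton loss by silicon-controlled termination. Ozonolysis of 2 (O3, CH2Cl2/MeOH, −78 °C; Me2S) cleaves its only alkene to the aldehyde 3-[(2S,3R)-3-(hydroxymethyl)-2-methyloxiran-2-yl]propanal F1. Seyferth–Fleming olefination of F1 with Ph3P=C(CH3)CH2SiMe3 (2.2 equiv; from ethyltriphenylphosphonium bromide, n-BuLi and (iodomethyl)trimethylsilane, then n-BuLi; THF, −78 °C to rt) gives the allylsilane {(2R,3S)-3-methyl-3-[4-methyl-5-(trimethylsilyl)pent-3-en-1-yl]oxiran-2-yl}methanol F2 as an E/Z mixture, both isomers leading to the same product later. The chemistry of steps 2 to 5 is then repeated in the silylated series: oxidation (SO3·pyridine, DMSO, Et3N, chosen to spare the allylsilane) to (2S,3S)-3-methyl-3-[4-methyl-5-(trimethylsilyl)pent-3-en-1-yl]oxirane-2-carbaldehyde F3, olefination with 4 to the silylated epoxy dienoate F4, i-Bu2AlH reduction to the silylated epoxy dienol F5, and silylation to its tert-butyldiphenylsilyl ether F6. With catalytic Me3SiOTf in CH2Cl2 at −78 °C, F6 should undergo the known intramolecular allylsilane–epoxide cyclization: the allylsilane, far more nucleophilic than the trisubstituted alkene, attacks C6 through C2, and the β-silyl cation loses Me3Si+, which returns as Me3SiOTf and silylates O5. The double bond can then only appear at C1=C16, and the product is 11.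

**Step 8.** What may go wrong: under the acidic conditions the dienylic C11–O bond ionises; the cation shares its charge with C7 and may be lost by fragmentation of the adjacent C5–C6 bond (ring opening driven by the C5 hydroxyl) or by scrambling of the C9=C10 geometry, and HBr may add to the isopropenyl group. Fallback (sets out from 12 and 19, comes back at 21): exchange the roles of the Wittig partners so that the ring fragment never meets acid. MnO2 (CH2Cl2, rt) oxidises only the allylic hydroxyl of 12 to (2E,4E)-5-[(1R,2S,5S)-2-hydroxy-2-methyl-5-(prop-1-en-2-yl)cyclopentyl]-3-methylpenta-2,4-dienal F7. NaBH4 (EtOH/THF, 0 °C) reduces 19 to (2E,4E,6E,8E,10E,12E,14E)-2,7,11,15,19-pentamethylicosa-2,4,6,8,10,12,14,18-octaen-1-ol F8, PPh3·HBr (MeOH, rt) converts it into the C25 triphenylphosphonium bromide F9, and NaOMe gives the C25 ylide F10. Wittig reaction of F10 with F7, followed by the same thermal isomerisation, gives 21.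

**Step 12.** What may go wrong: olefination of the sparingly soluble, weakly electrophilic C25 polyenal by the precious ylide 20 may be slow, with oxidative loss of polyene and a Z/E mixture that does not fully converge. Fallback (sets out from 13 and 17, comes back at 21): reverse the order of assembly. Ylide 20 (from 13, NaOMe, MeOH/CH2Cl2, 0 °C) is added to an excess of the small, soluble and reactive dialdehyde 17 to give the ring-end C25 aldehyde (2E,4E,6E,8E,10E,12E)-13-[(1R,2S,5S)-2-hydroxy-2-methyl-5-(prop-1-en-2-yl)cyclopentyl]-2,7,11-trimethyltrideca-2,4,6,8,10,12-hexaenal F11. The last bond (C11'=C12') is then formed by Wittig reaction of F11 with ylide 18, made from the inexpensive salt 16 and used in excess; thermal isomerisation gives 21.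

Further compounds
F1 | step 6 | 3-[(2S,3R)-3-(hydroxymethyl)-2-methyloxiran-2-yl]propanal | OC[C@H]1O[C@@]1(C)CCC=O
F2 | step 6 | {(2R,3S)-3-methyl-3-[4-methyl-5-(trimethylsilyl)pent-3-en-1-yl]oxiran-2-yl}methanol (E/Z mixture at the allylsilane) | OC[C@H]1O[C@@]1(C)CCC=C(C)C[Si](C)(C)C
F3 | step 6 | (2S,3S)-3-methyl-3-[4-methyl-5-(trimethylsilyl)pent-3-en-1-yl]oxirane-2-carbaldehyde | O=C[C@H]1O[C@@]1(C)CCC=C(C)C[Si](C)(C)C
F4 | step 6 | ethyl (2E,4E)-3-methyl-5-{(2R,3S)-3-methyl-3-[4-methyl-5-(trimethylsilyl)pent-3-en-1-yl]oxiran-2-yl}penta-2,4-dienoate | CCOC(=O)/C=C(C)/C=C/[C@H]1O[C@@]1(C)CCC=C(C)C[Si](C)(C)C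
F5 | step 6 | (2E,4E)-3-methyl-5-{(2R,3S)-3-methyl-3-[4-methyl-5-(trimethylsilyl)pent-3-en-1-yl]oxiran-2-yl}penta-2,4-dien-1-ol | OC/C=C(C)/C=C/[C@H]1O[C@@]1(C)CCC=C(C)C[Si](C)(C)C
F6 | step 6 | tert-butyldiphenylsilyl ether of F5 | CC(C)(C)[Si](c1ccccc1)(c1ccccc1)OC/C=C(C)/C=C/[C@H]2O[C@@]2(C)CCC=C(C)C[Si](C)(C)C
F7 | step 8 | (2E,4E)-5-[(1R,2S,5S)-2-hydroxy-2-methyl-5-(prop-1-en-2-yl)cyclopentyl]-3-methylpenta-2,4-dienal | C=C(C)[C@H]1CC[C@](C)(O)[C@@H]1/C=C/C(C)=C/C=O
F8 | step 8 | (2E,4E,6E,8E,10E,12E,14E)-2,7,11,15,19-pentamethylicosa-2,4,6,8,10,12,14,18-octaen-1-ol | OC/C(C)=C/C=C/C=C(C)/C=C/C=C(C)/C=C/C=C(\C)CCC=C(C)C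
F9 | step 8 | [(2E,4E,6E,8E,10E,12E,14E)-2,7,11,15,19-pentamethylicosa-2,4,6,8,10,12,14,18-octaen-1-yl]triphenylphosphonium bromide | [Br-].c1ccccc1[P+](c1ccccc1)(c1ccccc1)C/C(C)=C/C=C/C=C(C)/C=C/C=C(C)/C=C/C=C(\C)CCC=C(C)C
F10 | step 8 | ylide of F9 | c1ccccc1P(c1ccccc1)(c1ccccc1)=C/C(C)=C/C=C/C=C(C)/C=C/C=C(C)/C=C/C=C(\C)CCC=C(C)C
F11 | step 12 | (2E,4E,6E,8E,10E,12E)-13-[(1R,2S,5S)-2-hydroxy-2-methyl-5-(prop-1-en-2-yl)cyclopentyl]-2,7,11-trimethyltrideca-2,4,6,8,10,12-hexaenal | C=C(C)[C@H]1CC[C@](C)(O)[C@@H]1/C=C/C(C)=C/C=C/C(C)=C/C=C/C=C(C)/C=O
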